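## Retrosynthetic overview

1. The target is a (2R,3S)-gallocatechin (trans unit) whose ring-B 4'-oxygen is bound to C7 of a (2R,3R)-epigallocatechin (cis unit). Eight phenols are carried as benzyl ethers and released by one final hydrogenolysis.
2. Cis unit: the 3-ol comes from hydride reduction of a flavan-3-one. The ketone comes from oxidative deformylation of a 2-aryl-2H-chromene-3-carbaldehyde, made by aminocatalytic oxa-Michael/aldol annulation of a salicylaldehyde (ring A) with a cinnamaldehyde (ring B).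
3. Trans unit: ring C comes from chiral-ketone-catalysed epoxidation of an E-2-cinnamylphenol and 6-endo epoxide opening. The alkene comes from a 2'-hydroxychalcone.
4. Diaryl ether: SNAr of a 4-hydroxybenzaldehyde (future ring B of the trans unit) on 2,4,6-trifluorobenzonitrile (future ring A of the cis unit; the nitrile is a masked aldehyde).
5. Order of ring formation: diaryl ether first, then ring C of the trans unit, then ring C of the cis unit.

Assumption: 3,5-bis(benzyloxy)-4-hydroxybenzaldehyde and 1-[2,4-bis(benzyloxy)-6-hydroxyphenyl]ethan-1-one are taken as purchasable catalogue compounds.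

Shorthand in names: chroman = 3,4-dihydro-2H-chromene; ArUO– = 2,6-bis(benzyloxy)-4-[(2R,3S)-5,7-bis(benzyloxy)-3-hydroxychroman-2-yl]phenoxy (the benzylated trans unit bound through its 4'-oxygen).

## Route

Step 1
Reactants: 1 3,5-bis(benzyloxy)-4-hydroxybenzaldehyde; 2 2,4,6-trifluorobenzonitrile
Product: 3 4-[2,6-bis(benzyloxy)-4-formylphenoxy]-2,6-difluorobenzonitrile
Conditions: K2CO3, DMF, 25 → 50 °C (1.2 equiv of 2)
Reagents that add atoms: none
Why: SNAr diaryl ether synthesis in which the bulky 2,6-dialkoxyphenoxide of 1 attacks the fluorine para to the nitrile, the most activated and least hindered position, so the ether that joins the two flavan units is fixed at the start.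

Step 2
Reactants: 3 4-[2,6-bis(benzyloxy)-4-formylphenoxy]-2,6-difluorobenzonitrile; 4 benzyl alcohol (2.2 equiv used, two equivalents incorporated)
Product: 5 2,6-bis(benzyloxy)-4-[2,6-bis(benzyloxy)-4-formylphenoxy]benzonitrile
Conditions: BnOH (2.2 equiv), NaH (2.2 equiv), DMF, 0 → 40 °C
Reagents that add atoms: benzyl alcohol, OCc1ccccc1 (the second equivalent of 4, which replaces the second fluorine)
Why: Double SNAr in which the two remaining fluorines, each ortho to the nitrile, are displaced one after the other by two equivalents of sodium benzyloxide; the aldehyde rests reversibly as its hemiacetal alkoxide, and the small excess of alkoxide leaves the para aryloxy group in place.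

Step 3
Reactants: 5 2,6-bis(benzyloxy)-4-[2,6-bis(benzyloxy)-4-formylphenoxy]benzonitrile; 6 1-[2,4-bis(benzyloxy)-6-hydroxyphenyl]ethan-1-one
Product: 7 2,6-bis(benzyloxy)-4-{2,6-bis(benzyloxy)-4-[(E)-3-[2,4-bis(benzyloxy)-6-hydroxyphenyl]-3-oxoprop-1-enyl]phenoxy}benzonitrile
Conditions: KOH, EtOH–THF, 25 °C
Reagents that add atoms: none
Why: Claisen–Schmidt aldol condensation of the acetophenone enolate with the only aldehyde present gives the E-2'-hydroxychalcone, and the hindered nitrile is inert to ethanolic KOH at this temperature.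

Step 4
Reactants: 7 2,6-bis(benzyloxy)-4-{2,6-bis(benzyloxy)-4-[(E)-3-[2,4-bis(benzyloxy)-6-hydroxyphenyl]-3-oxoprop-1-enyl]phenoxy}benzonitrile
Product: 9 2,6-bis(benzyloxy)-4-{2,6-bis(benzyloxy)-4-[(E)-3-[2,4-bis(benzyloxy)-6-hydroxyphenyl]prop-1-enyl]phenoxy}benzonitrile, via chalcone ethyl carbonate 8 (not isolated)
Conditions: ClCO2Et, Et3N, THF, 0 °C; then NaBH4, H2O, 0 → 25 °C
Reagents that add atoms: ethyl chloroformate, CCOC(=O)Cl (its atoms are present only in intermediate 8 and are lost again before 9)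
Why: Reductive deoxygenation of an o-acylphenol through its ethyl carbonate, in which NaBH4 reduces the ketone, the carbonate migrates and is expelled to an o-quinone methide, and a second hydride adds at the benzylic carbon; this gives the E-1,3-diarylpropene with the alkene conjugated to ring B and leaves nitrile and benzyl ethers untouched.

Step 5
Reactants: 9 2,6-bis(benzyloxy)-4-{2,6-bis(benzyloxy)-4-[(E)-3-[2,4-bis(benzyloxy)-6-hydroxyphenyl]prop-1-enyl]phenoxy}benzonitrile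
Product: 11 2,6-bis(benzyloxy)-4-{2,6-bis(benzyloxy)-4-[(2R,3S)-5,7-bis(benzyloxy)-3-hydroxychroman-2-yl]phenoxy}benzonitrile, via (2S,3S)-epoxide 10 (not isolated)
Conditions: 1,2:4,5-di-O-isopropylidene-β-L-erythro-2,3-hexodiulo-2,6-pyranose (L-fructose-derived Shi ketone, 30 mol %), KHSO5 (as 2KHSO5·KHSO4·K2SO4), K2CO3, Bu4NHSO4, Na2B4O7 buffer (pH 10.5), MeCN–CH2(OMe)2–H2O, 0 °C; then TsOH·H2O (5 mol %), CH2Cl2, 0 °C
Reagents that add atoms: potassium peroxymonosulfate (KHSO5), [K+].[O-]S(=O)(=O)OO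
Why: Shi asymmetric epoxidation through a spiro dioxirane transition state sets the first two stereocentres as the (2S,3S)-epoxide (the L-fructose ketone gives the mirror image of the (R,R)-epoxides that the D-fructose ketone gives with E-alkenes), and acid then triggers 6-endo opening by the phenol at the benzylic carbon with inversion, which closes ring C of the trans unit as the 2,3-trans (2R,3S) chromanol.

Step 6
Reactants: 11 2,6-bis(benzyloxy)-4-(ArUO)benzonitrile
Product: 13 2,6-bis(benzyloxy)-4-(ArUO)benzaldehyde, via aldimine 12 (not isolated)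
Conditions: i-Bu2AlH (3 equiv), CH2Cl2, −78 → 0 °C; then 1 M HCl, 0 °C
Reagents that add atoms: water, O
Why: Partial nitrile reduction with i-Bu2AlH stops at the N-aluminated aldimine, which is hydrolysed to the aldehyde on acidic work-up, the free 3-OH only consuming one equivalent of hydride.

Step 7
Reactants: 13 2,6-bis(benzyloxy)-4-(ArUO)benzaldehyde
Product: 14 2-(benzyloxy)-6-hydroxy-4-(ArUO)benzaldehyde
Conditions: MgBr2·OEt2 (3 equiv), toluene–Et2O, 25 → 60 °C; then 1 M HCl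
Reagents that add atoms: none
Why: Chelation-controlled mono-debenzylation in which MgBr2 bridges the aldehyde oxygen and one ortho benzyloxy oxygen and bromide removes that benzyl group; the magnesium phenoxide chelate then shields the second ortho ether, and benzyl ethers without an ortho carbonyl are not cleaved.

Step 8
Reactants: 15 3,4,5-tris(benzyloxy)benzaldehyde; 16 (triphenylphosphoranylidene)acetaldehyde
Product: 17 (E)-3-[3,4,5-tris(benzyloxy)phenyl]prop-2-enal
Conditions: toluene, 80 °C (1.1 equiv of 16)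
Reagents that add atoms: none
Why: Wittig two-carbon homologation with the stabilised formylmethylene ylide gives the E-cinnamaldehyde.

Step 9
Reactants: 14 2-(benzyloxy)-6-hydroxy-4-(ArUO)benzaldehyde; 17 (E)-3-[3,4,5-tris(benzyloxy)phenyl]prop-2-enal
Product: 18 (R)-5-(benzyloxy)-7-(ArUO)-2-[3,4,5-tris(benzyloxy)phenyl]-2H-chromene-3-carbaldehyde
Conditions: (S)-2-[diphenyl(trimethylsilyloxy)methyl]pyrrolidine (20 mol %), 2-nitrobenzoic acid (20 mol %), 4 Å molecular sieves, toluene, 25 °C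
Reagents that add atoms: none
Why: Aminocatalytic domino oxa-Michael/aldol condensation (iminium then enamine activation) in which the phenol of 14 adds to the Si face of the E-iminium ion of 17, the Re face being shielded by the diphenyl(silyloxy)methyl group of the (S)-catalyst, and the enamine then closes onto the ortho aldehyde with loss of water; this forms ring C of the cis unit and sets its C2 as R.

Step 10
Reactants: 18 (R)-5-(benzyloxy)-7-(ArUO)-2-[3,4,5-tris(benzyloxy)phenyl]-2H-chromene-3-carbaldehyde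
Product: 20 (R)-5-(benzyloxy)-7-(ArUO)-2-[3,4,5-tris(benzyloxy)phenyl]chroman-3-one, via enol formate 19 (not isolated)
Conditions: mCPBA (1.1 equiv), NaHCO3, CH2Cl2, 0 °C; then KHCO3, MeOH, 0 °C
Reagents that add atoms: mCPBA, O=C(OO)c1cccc(Cl)c1
Why: Proposed new method: a vinylogous Dakin-type Baeyer–Villiger oxidation of a 2-aryl-2H-chromene-3-carbaldehyde that forms the C3–O bond of the cis unit; the 5,7-dioxygenated ring A pushes electron density through C4=C3, so in the Criegee adduct of the aldehyde the electron-rich C3 alkenyl carbon migrates to oxygen in preference to hydride, as the aryl group does in the Dakin oxidation of a 2,4,6-trialkoxybenzaldehyde, and mild methanolysis of the enol formate then gives the flavan-3-one by tautomerisation without touching C2; the closest known reactions are the Dakin oxidation and the peracid Baeyer–Villiger oxidation of α,β-unsaturated aldehydes to vinyl formates, which to my knowledge have not been shown on 2-aryl-2H-chromene-3-carbaldehydes as an entry to flavan-3-ones.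

Step 11
Reactants: 20 (R)-5-(benzyloxy)-7-(ArUO)-2-[3,4,5-tris(benzyloxy)phenyl]chroman-3-one
Product: 21 (2R,3R)-5-(benzyloxy)-7-(ArUO)-2-[3,4,5-tris(benzyloxy)phenyl]chroman-3-ol
Conditions: LiBH(s-Bu)3 (2.5 equiv), THF, −78 °C; then H2O
Reagents that add atoms: none
Why: Diastereoselective ketone reduction in which the bulky hydride attacks the chroman-3-one from the face opposite the equatorial 2-aryl group and gives the axial alcohol, that is the 2,3-cis (2R,3R) isomer, as established for benzylated flavan-3-ones.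

Step 12
Reactants: 21 (2R,3R)-5-(benzyloxy)-7-(ArUO)-2-[3,4,5-tris(benzyloxy)phenyl]chroman-3-ol
Product: 22 (2R,3S)-2-{4-[((2R,3R)-3,5-dihydroxy-2-(3,4,5-trihydroxyphenyl)chroman-7-yl)oxy]-3,5-dihydroxyphenyl}chroman-3,5,7-triol (CNP0298095.1)
Conditions: H2 (1 atm), Pd(OH)2/C, THF–MeOH, 25 °C
Reagents that add atoms: none
Why: Hydrogenolysis of all eight benzyl ethers under neutral conditions leaves the diaryl ether, the benzylic ring C–O bonds and the four stereocentres unchanged.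

## Compound list

1 | 3,5-bis(benzyloxy)-4-hydroxybenzaldehyde | O=Cc1cc(OCc2ccccc2)c(O)c(OCc2ccccc2)c1 | starting material
2 | 2,4,6-trifluorobenzonitrile | N#Cc1c(F)cc(F)cc1F | starting material
3 | 4-[2,6-bis(benzyloxy)-4-formylphenoxy]-2,6-difluorobenzonitrile | O=Cc1cc(OCc2ccccc2)c(Oc2cc(F)c(C#N)c(F)c2)c(OCc2ccccc2)c1 | intermediate
4 | benzyl alcohol | OCc1ccccc1 | starting material
5 | 2,6-bis(benzyloxy)-4-[2,6-bis(benzyloxy)-4-formylphenoxy]benzonitrile | O=Cc1cc(OCc2ccccc2)c(Oc2cc(OCc3ccccc3)c(C#N)c(OCc3ccccc3)c2)c(OCc2ccccc2)c1 | intermediate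
6 | 1-[2,4-bis(benzyloxy)-6-hydroxyphenyl]ethan-1-one | CC(=O)c1c(O)cc(OCc2ccccc2)cc1OCc1ccccc1 | starting material
7 | 2,6-bis(benzyloxy)-4-{2,6-bis(benzyloxy)-4-[(E)-3-[2,4-bis(benzyloxy)-6-hydroxyphenyl]-3-oxoprop-1-enyl]phenoxy}benzonitrile (2'-hydroxychalcone) | O=C(/C=C/c1cc(OCc2ccccc2)c(Oc2cc(OCc3ccccc3)c(C#N)c(OCc3ccccc3)c2)c(OCc2ccccc2)c1)c1c(O)cc(OCc2ccccc2)cc1OCc1ccccc1 | intermediate
8 | 3,5-bis(benzyloxy)-2-[(E)-3-{3,5-bis(benzyloxy)-4-[3,5-bis(benzyloxy)-4-cyanophenoxy]phenyl}prop-2-enoyl]phenyl ethyl carbonate | O=C(/C=C/c1cc(OCc2ccccc2)c(Oc2cc(OCc3ccccc3)c(C#N)c(OCc3ccccc3)c2)c(OCc2ccccc2)c1)c1c(OC(=O)OCC)cc(OCc2ccccc2)cc1OCc1ccccc1 | intermediate (not isolated)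
9 | 2,6-bis(benzyloxy)-4-{2,6-bis(benzyloxy)-4-[(E)-3-[2,4-bis(benzyloxy)-6-hydroxyphenyl]prop-1-enyl]phenoxy}benzonitrile (E-2-cinnamylphenol) | Oc1cc(OCc2ccccc2)cc(OCc2ccccc2)c1C/C=C/c1cc(OCc2ccccc2)c(Oc2cc(OCc3ccccc3)c(C#N)c(OCc3ccccc3)c2)c(OCc2ccccc2)c1 | intermediate
10 | 2,6-bis(benzyloxy)-4-{2,6-bis(benzyloxy)-4-[(2S,3S)-3-[2,4-bis(benzyloxy)-6-hydroxybenzyl]oxiran-2-yl]phenoxy}benzonitrile | Oc1cc(OCc2ccccc2)cc(OCc2ccccc2)c1C[C@@H]1O[C@H]1c1cc(OCc2ccccc2)c(Oc2cc(OCc3ccccc3)c(C#N)c(OCc3ccccc3)c2)c(OCc2ccccc2)c1 | intermediate (not isolated)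
11 | 2,6-bis(benzyloxy)-4-{2,6-bis(benzyloxy)-4-[(2R,3S)-5,7-bis(benzyloxy)-3-hydroxychroman-2-yl]phenoxy}benzonitrile | c1ccccc1COc1cc(OCc2ccccc2)c2c(c1)O[C@H](c1cc(OCc3ccccc3)c(Oc3cc(OCc4ccccc4)c(C#N)c(OCc4ccccc4)c3)c(OCc3ccccc3)c1)[C@@H](O)C2 | intermediate
12 | imine (ArCH=NH) of 2,6-bis(benzyloxy)-4-(ArUO)benzaldehyde, present in the flask as its N-diisobutylaluminium derivative | c1ccccc1COc1cc(OCc2ccccc2)c2c(c1)O[C@H](c1cc(OCc3ccccc3)c(Oc3cc(OCc4ccccc4)c(C=N)c(OCc4ccccc4)c3)c(OCc3ccccc3)c1)[C@@H](O)C2 | intermediate (not isolated)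
13 | 2,6-bis(benzyloxy)-4-(ArUO)benzaldehyde | c1ccccc1COc1cc(OCc2ccccc2)c2c(c1)O[C@H](c1cc(OCc3ccccc3)c(Oc3cc(OCc4ccccc4)c(C=O)c(OCc4ccccc4)c3)c(OCc3ccccc3)c1)[C@@H](O)C2 | intermediate
14 | 2-(benzyloxy)-6-hydroxy-4-(ArUO)benzaldehyde | c1ccccc1COc1cc(OCc2ccccc2)c2c(c1)O[C@H](c1cc(OCc3ccccc3)c(Oc3cc(OCc4ccccc4)c(C=O)c(O)c3)c(OCc3ccccc3)c1)[C@@H](O)C2 | intermediate
15 | 3,4,5-tris(benzyloxy)benzaldehyde | O=Cc1cc(OCc2ccccc2)c(OCc2ccccc2)c(OCc2ccccc2)c1 | starting material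
16 | (triphenylphosphoranylidene)acetaldehyde | O=CC=P(c1ccccc1)(c1ccccc1)c1ccccc1 | starting material
17 | (E)-3-[3,4,5-tris(benzyloxy)phenyl]prop-2-enal | O=C/C=C/c1cc(OCc2ccccc2)c(OCc2ccccc2)c(OCc2ccccc2)c1 | intermediate
18 | (R)-5-(benzyloxy)-7-(ArUO)-2-[3,4,5-tris(benzyloxy)phenyl]-2H-chromene-3-carbaldehyde | c1ccccc1COc1cc(OCc2ccccc2)c2c(c1)O[C@H](c1cc(OCc3ccccc3)c(Oc3cc(OCc4ccccc4)c4C=C(C=O)[C@@H](c5cc(OCc6ccccc6)c(OCc6ccccc6)c(OCc6ccccc6)c5)Oc4c3)c(OCc3ccccc3)c1)[C@@H](O)C2 | intermediate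
19 | (R)-5-(benzyloxy)-7-(ArUO)-2-[3,4,5-tris(benzyloxy)phenyl]-2H-chromen-3-yl formate | c1ccccc1COc1cc(OCc2ccccc2)c2c(c1)O[C@H](c1cc(OCc3ccccc3)c(Oc3cc(OCc4ccccc4)c4C=C(OC=O)[C@@H](c5cc(OCc6ccccc6)c(OCc6ccccc6)c(OCc6ccccc6)c5)Oc4c3)c(OCc3ccccc3)c1)[C@@H](O)C2 | intermediate (not isolated)
20 | (R)-5-(benzyloxy)-7-(ArUO)-2-[3,4,5-tris(benzyloxy)phenyl]chroman-3-one | c1ccccc1COc1cc(OCc2ccccc2)c2c(c1)O[C@H](c1cc(OCc3ccccc3)c(Oc3cc(OCc4ccccc4)c4CC(=O)[C@@H](c5cc(OCc6ccccc6)c(OCc6ccccc6)c(OCc6ccccc6)c5)Oc4c3)c(OCc3ccccc3)c1)[C@@H](O)C2 | intermediate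
21 | (2R,3R)-5-(benzyloxy)-7-(ArUO)-2-[3,4,5-tris(benzyloxy)phenyl]chroman-3-ol | c1ccccc1COc1cc(OCc2ccccc2)c2c(c1)O[C@H](c1cc(OCc3ccccc3)c(Oc3cc(OCc4ccccc4)c4C[C@@H](O)[C@@H](c5cc(OCc6ccccc6)c(OCc6ccccc6)c(OCc6ccccc6)c5)Oc4c3)c(OCc3ccccc3)c1)[C@@H](O)C2 | intermediate
22 | (2R,3S)-2-{4-[((2R,3R)-3,5-dihydroxy-2-(3,4,5-trihydroxyphenyl)chroman-7-yl)oxy]-3,5-dihydroxyphenyl}chroman-3,5,7-triol | Oc1cc(O)c2c(c1)O[C@H](c1cc(O)c(Oc3cc(O)c4c(c3)O[C@H](c3cc(O)c(O)c(O)c3)[C@H](O)C4)c(O)c1)[C@@H](O)C2 | target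

## Step count and risks

Total step count: 12. Longest linear sequence: 11 steps (1 → 3 → 5 → 7 → 9 → 11 → 13 → 14 → 18 → 20 → 21 → 22); step 8 is a one-step side branch.

The three steps most likely to fail:

Step 5 (epoxidation of a free, electron-rich phenol). The phenol may be oxidised by the dioxirane, or its phenoxide may open the epoxide in the 5-exo mode before acid is added. Fallback, setting out from 9: silylate the phenol (t-BuMe2SiCl, imidazole, DMF) to the silyl ether F1. Run the same chiral-ketone epoxidation on F1 to the silylated (2S,3S)-epoxide F2. Unmask with Bu4NF/AcOH, which releases epoxide 10, and close the ring with TsOH as before. The sequence comes back to the route at 11, at the cost of one extra isolated step.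

Step 9 (annulation with a strongly deactivated salicylaldehyde). The aldehyde of 14 carries three oxygen donors in ortho/para positions, so the aldol closure may be slow and the reversible oxa-Michael step may erode selectivity. Fallback, setting out from 14 (ring B again from 15): Henry condensation of 15 with MeNO2 (NH4OAc, AcOH, 90 °C) gives the nitrostyrene F3. The known tandem oxa-Michael–Henry reaction of 14 with F3 under chiral pyrrolidine/salicylic acid catalysis, with the catalyst enantiomer chosen for the R product, gives the (R)-3-nitro-2H-chromene F4; here the amine condenses with the salicylaldehyde and so activates the weak electrophile, and the ring is closed by a nitronate. Fe powder in AcOH reduces F4 to the enamine F5, which hydrolyses in the same pot to the ketone. This comes back to the route at 20 and bypasses step 10; diastereomers from imperfect control are removed at 21.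

Step 10 (the proposed new oxidative deformylation). Possible failures are epoxidation of the electron-rich enol formate by excess peracid, hydride instead of alkenyl migration (giving the carboxylic acid), or C2 epimerisation of the ketone during methanolysis. Fallback by known chemistry, setting out from 18: Pinnick oxidation (NaClO2, NaH2PO4, 2-methyl-2-butene, t-BuOH–H2O) gives the carboxylic acid F6. Curtius rearrangement ((PhO)2P(O)N3, Et3N, toluene, 25 → 80 °C) proceeds by way of the acyl azide F7 to the vinyl isocyanate F8. Aqueous HCl–THF hydrolyses F8 through the enamine F5 to the ketone, coming back to the route at 20.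

## Further compounds

F1 | step 5 | 2,6-bis(benzyloxy)-4-{2,6-bis(benzyloxy)-4-[(E)-3-{2,4-bis(benzyloxy)-6-[(tert-butyldimethylsilyl)oxy]phenyl}prop-1-enyl]phenoxy}benzonitrile | CC(C)(C)[Si](C)(C)Oc1cc(OCc2ccccc2)cc(OCc2ccccc2)c1C/C=C/c1cc(OCc2ccccc2)c(Oc2cc(OCc3ccccc3)c(C#N)c(OCc3ccccc3)c2)c(OCc2ccccc2)c1
F2 | step 5 | 2,6-bis(benzyloxy)-4-{2,6-bis(benzyloxy)-4-[(2S,3S)-3-{2,4-bis(benzyloxy)-6-[(tert-butyldimethylsilyl)oxy]benzyl}oxiran-2-yl]phenoxy}benzonitrile | CC(C)(C)[Si](C)(C)Oc1cc(OCc2ccccc2)cc(OCc2ccccc2)c1C[C@@H]1O[C@H]1c1cc(OCc2ccccc2)c(Oc2cc(OCc3ccccc3)c(C#N)c(OCc3ccccc3)c2)c(OCc2ccccc2)c1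
F3 | step 9 | (E)-1,2,3-tris(benzyloxy)-5-(2-nitroethenyl)benzene | [O-][N+](=O)/C=C/c1cc(OCc2ccccc2)c(OCc2ccccc2)c(OCc2ccccc2)c1
F4 | step 9 | (R)-5-(benzyloxy)-7-(ArUO)-3-nitro-2-[3,4,5-tris(benzyloxy)phenyl]-2H-chromene | c1ccccc1COc1cc(OCc2ccccc2)c2c(c1)O[C@H](c1cc(OCc3ccccc3)c(Oc3cc(OCc4ccccc4)c4C=C([N+](=O)[O-])[C@@H](c5cc(OCc6ccccc6)c(OCc6ccccc6)c(OCc6ccccc6)c5)Oc4c3)c(OCc3ccccc3)c1)[C@@H](O)C2
F5 | step 9 | (R)-5-(benzyloxy)-7-(ArUO)-2-[3,4,5-tris(benzyloxy)phenyl]-2H-chromen-3-amine (enamine) | c1ccccc1COc1cc(OCc2ccccc2)c2c(c1)O[C@H](c1cc(OCc3ccccc3)c(Oc3cc(OCc4ccccc4)c4C=C(N)[C@@H](c5cc(OCc6ccccc6)c(OCc6ccccc6)c(OCc6ccccc6)c5)Oc4c3)c(OCc3ccccc3)c1)[C@@H](O)C2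
F6 | step 10 | (R)-5-(benzyloxy)-7-(ArUO)-2-[3,4,5-tris(benzyloxy)phenyl]-2H-chromene-3-carboxylic acid | c1ccccc1COc1cc(OCc2ccccc2)c2c(c1)O[C@H](c1cc(OCc3ccccc3)c(Oc3cc(OCc4ccccc4)c4C=C(C(=O)O)[C@@H](c5cc(OCc6ccccc6)c(OCc6ccccc6)c(OCc6ccccc6)c5)Oc4c3)c(OCc3ccccc3)c1)[C@@H](O)C2
F7 | step 10 | (R)-5-(benzyloxy)-7-(ArUO)-2-[3,4,5-tris(benzyloxy)phenyl]-2H-chromene-3-carbonyl azide | c1ccccc1COc1cc(OCc2ccccc2)c2c(c1)O[C@H](c1cc(OCc3ccccc3)c(Oc3cc(OCc4ccccc4)c4C=C(C(=O)N=[N+]=[N-])[C@@H](c5cc(OCc6ccccc6)c(OCc6ccccc6)c(OCc6ccccc6)c5)Oc4c3)c(OCc3ccccc3)c1)[C@@H](O)C2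
F8 | step 10 | (R)-5-(benzyloxy)-7-(ArUO)-3-isocyanato-2-[3,4,5-tris(benzyloxy)phenyl]-2H-chromene | c1ccccc1COc1cc(OCc2ccccc2)c2c(c1)O[C@H](c1cc(OCc3ccccc3)c(Oc3cc(OCc4ccccc4)c4C=C(N=C=O)[C@@H](c5cc(OCc6ccccc6)c(OCc6ccccc6)c(OCc6ccccc6)c5)Oc4c3)c(OCc3ccccc3)c1)[C@@H](O)C2
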